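**Plan**
- Retrosynthetic cuts: first the geometry of the exocyclic C1=CH bond (Z from E); then that bond itself, back to a C1 ketone and a 4-methoxybenzyl Grignard reagent; then ring bond C3–C3a, opening the indane to an acyclic triaryl enone; last the enone's aryl–carbonyl bond and its Cα=Cβ bond.
- Forward order: the chain is joined first (Perkin condensation, Weinreb amide, aryl Grignard), the five-membered ring then closes in one acid-catalysed Nazarov step, and the benzylidene carbon, global demethylation and alkene inversion follow.
- Enabling feature: with C1 as the benzylidene carbon, C3 carries the 4-oxygenated phenyl ring and is bonded to C3a of ring A, which is ortho to the C4 oxygen and para to the C6 oxygen. A cation-stabilised C3 and a nucleophilic C3a are therefore matched once C1 is a carbonyl group.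
- Stereochemistry: C3 from the sense of conrotation imposed by a chiral Brønsted-acid counter-anion; C2 from thermodynamic (trans) protonation next to the ketone; the Z alkene from triplet-sensitised E-to-Z isomerisation in the last step.

Key step: step 4

Assumption: the sense of induction of the chiral acid in step 4 cannot be predicted, so the enantiomer used is assumed to be the one that delivers the (2S,3S) series; 11 is taken as the commercial THF solution.

**Route**

Step 1
Reactants: 1 3,5-dimethoxyphenylacetic acid; 2 4-methoxybenzaldehyde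
Product: 3 (E)-2-(3,5-dimethoxyphenyl)-3-(4-methoxyphenyl)prop-2-enoic acid
Conditions: Ac2O, Et3N, 120 °C; then aq. HCl, recrystallisation
Reagents that add atoms: none
Why: Perkin condensation of an arylacetic acid with an aromatic aldehyde is reversible up to the elimination and is known to give the E acid with the two aryl groups cis, which fixes the enone geometry needed in step 4.

Step 2
Reactants: 3 (E)-2-(3,5-dimethoxyphenyl)-3-(4-methoxyphenyl)prop-2-enoic acid
Product: 5 (E)-2-(3,5-dimethoxyphenyl)-N-methoxy-3-(4-methoxyphenyl)-N-methylprop-2-enamide, via acid chloride 4 (not isolated)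
Conditions: (COCl)2, cat. DMF, CH2Cl2, 0 °C to rt, concentrate; MeNH(OMe)·HCl, Et3N, CH2Cl2, 0 °C to rt
Reagents that add atoms: N,O-dimethylhydroxylamine hydrochloride, CNOC.Cl
Why: Weinreb amide formation through the acid chloride acts only at the carboxyl group, so the trisubstituted E alkene should be carried through unchanged.

Step 3
Reactants: 5 (E)-2-(3,5-dimethoxyphenyl)-N-methoxy-3-(4-methoxyphenyl)-N-methylprop-2-enamide; 6 1-bromo-3,5-dimethoxybenzene
Product: 8 (E)-1,2-bis(3,5-dimethoxyphenyl)-3-(4-methoxyphenyl)prop-2-en-1-one, via 3,5-dimethoxyphenylmagnesium bromide 7 (not isolated)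
Conditions: 6, Mg, cat. I2, THF, reflux; then 5, THF, 0 °C to rt; 1 M HCl
Reagents that add atoms: none
Why: Weinreb ketone synthesis, in which the Grignard adduct is held as a chelated tetrahedral magnesium species until acidic work-up, so over-addition and conjugate addition at the hindered β-carbon are avoided and the alkene geometry is retained.

Step 4
Reactants: 8 (E)-1,2-bis(3,5-dimethoxyphenyl)-3-(4-methoxyphenyl)prop-2-en-1-one
Product: 10 (2S,3S)-2-(3,5-dimethoxyphenyl)-4,6-dimethoxy-3-(4-methoxyphenyl)-2,3-dihydro-1H-inden-1-one, via indenol enol 9 (not isolated)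
Conditions: 3,3'-bis(9-phenanthryl)-5,5',6,6',7,7',8,8'-octahydro-1,1'-binaphthalene-2,2'-diyl N-(trifluoromethylsulfonyl)phosphoramide (10 mol%, enantiomer chosen for the required C3 configuration), CHCl3, 0 to 25 °C; then basic Al2O3
Reagents that add atoms: none
Why: Proposed new method: O-protonation of 8 by the chiral N-triflylphosphoramide gives a hydroxypentadienyl cation over C3, C2, C1, C7a and C3a, held to its anion by a hydrogen bond, and conrotatory 4π-electrocyclisation joins the anisyl-stabilised C3 to C3a, the ring A carbon ortho and para to the two methoxy groups; the closest known reaction types are N-triflylphosphoramide-catalysed asymmetric Nazarov cyclisations of activated divinyl ketones and the racemic acid-promoted Nazarov closure of 3,5-dimethoxyphenyl vinyl ketones, whereas counter-anion control of an aryl vinyl ketone closure is unproven. The five-membered ring closes in the thermally allowed conrotatory 4π electrocyclic mode of the pentadienyl cation, so the direction of rotation at C3 defines that centre. C3 (S) is set by catalyst control, the chiral anion biasing the torquoselectivity of the cation it is paired with, and the transient sp3 centre at C3a is erased when the Wheland intermediate rearomatises to enol 9. C2 (S) is set by substrate control under thermodynamic conditions, because ketonisation of 9 is reversible under the acid and on basic alumina and the trans arrangement of the two aryl groups is the more stable. The step needs closure onto ring A only and one sense of conrotation: the first is secured because both ortho positions of the ketone-bearing ring are equivalent and doubly activated while the α-aryl ring cannot reach C3. The second rests on the single E geometry of 8, which places the anisyl group outside and hydrogen inside the U-shaped cation, and on a low temperature that suppresses the uncatalysed background.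

Step 5
Reactants: 10 (2S,3S)-2-(3,5-dimethoxyphenyl)-4,6-dimethoxy-3-(4-methoxyphenyl)-2,3-dihydro-1H-inden-1-one; 11 4-methoxybenzylmagnesium chloride
Product: 12 (1R,2S,3S)-2-(3,5-dimethoxyphenyl)-4,6-dimethoxy-1-[(4-methoxyphenyl)methyl]-3-(4-methoxyphenyl)-2,3-dihydro-1H-inden-1-ol
Conditions: 10, CeCl3 (anhydrous), THF, rt; then 11, −78 to 0 °C; aq. NH4Cl
Reagents that add atoms: none
Why: CeCl3-promoted Grignard 1,2-addition suppresses deprotonation of the acidic C2–H (any enolate returns trans-10 on work-up with C3 intact), and the benzyl group should enter C1 from the face opposite the adjacent C2 aryl group, which sets C1 as R with the hydroxyl group anti to C2–H.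

Step 6
Reactants: 12 (1R,2S,3S)-2-(3,5-dimethoxyphenyl)-4,6-dimethoxy-1-[(4-methoxyphenyl)methyl]-3-(4-methoxyphenyl)-2,3-dihydro-1H-inden-1-ol
Product: 13 (1E,2S,3S)-2-(3,5-dimethoxyphenyl)-4,6-dimethoxy-3-(4-methoxyphenyl)-1-[(4-methoxyphenyl)methylidene]-2,3-dihydro-1H-indene
Conditions: Burgess reagent (methyl N-(triethylammoniosulfonyl)carbamate), toluene, 50 °C
Reagents that add atoms: none
Why: Burgess dehydration is a syn-elimination through the sulfamate ester in a neutral medium, and since C2–H lies on the face opposite the leaving group only the exocyclic CH2 hydrogens are available, so the alkene should form outside the ring as the less strained E isomer without a free cation and without touching C2 or C3 (the geometry is not critical because step 8 resets it).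

Step 7
Reactants: 13 (1E,2S,3S)-2-(3,5-dimethoxyphenyl)-4,6-dimethoxy-3-(4-methoxyphenyl)-1-[(4-methoxyphenyl)methylidene]-2,3-dihydro-1H-indene
Product: 14 (1E,2S,3S)-2-(3,5-dihydroxyphenyl)-3-(4-hydroxyphenyl)-1-[(4-hydroxyphenyl)methylidene]-2,3-dihydro-1H-indene-4,6-diol
Conditions: BBr3 (excess), CH2Cl2, −78 to 25 °C; then H2O at 0 °C
Reagents that add atoms: none
Why: BBr3 cleavage of aryl methyl ethers (boron complexation, bromide attack on methyl) is the standard global demethylation of permethylated stilbenoid oligomers and should leave the two sp3 stereocentres and the trisubstituted alkene in place when quenched cold.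

Step 8
Reactants: 14 (1E,2S,3S)-2-(3,5-dihydroxyphenyl)-3-(4-hydroxyphenyl)-1-[(4-hydroxyphenyl)methylidene]-2,3-dihydro-1H-indene-4,6-diol
Product: 15 (1Z,2S,3S)-2-(3,5-dihydroxyphenyl)-3-(4-hydroxyphenyl)-1-[(4-hydroxyphenyl)methylidene]-2,3-dihydro-1H-indene-4,6-diol
Conditions: fac-Ir(ppy)3 (ppy = 2-phenylpyridinato, 1 mol%), degassed MeCN–MeOH, blue LEDs (450 nm), 25 °C; reverse-phase HPLC, recovered 14 recycled
Reagents that add atoms: none
Why: Triplet-sensitised E-to-Z alkene isomerisation: energy transfer from excited Ir(ppy)3 gives a twisted styrenyl triplet that relaxes to either geometry, and the E isomer, whose ring A and 4-hydroxyphenyl ring form a nearly planar stilbene unit, is re-excited preferentially, so the more twisted Z isomer should accumulate while C2 and C3 are not involved.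

**Compound list**

1 | 3,5-dimethoxyphenylacetic acid | OC(=O)Cc1cc(OC)cc(OC)c1 | starting material
2 | 4-methoxybenzaldehyde | COc1ccc(C=O)cc1 | starting material
3 | (E)-2-(3,5-dimethoxyphenyl)-3-(4-methoxyphenyl)prop-2-enoic acid (aryl groups cis) | OC(=O)/C(c1cc(OC)cc(OC)c1)=C/c1ccc(OC)cc1 | intermediate
4 | (E)-2-(3,5-dimethoxyphenyl)-3-(4-methoxyphenyl)prop-2-enoyl chloride | ClC(=O)/C(c1cc(OC)cc(OC)c1)=C/c1ccc(OC)cc1 | intermediate (not isolated)
5 | (E)-2-(3,5-dimethoxyphenyl)-N-methoxy-3-(4-methoxyphenyl)-N-methylprop-2-enamide | CON(C)C(=O)/C(c1cc(OC)cc(OC)c1)=C/c1ccc(OC)cc1 | intermediate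
6 | 1-bromo-3,5-dimethoxybenzene | COc1cc(Br)cc(OC)c1 | starting material
7 | 3,5-dimethoxyphenylmagnesium bromide | COc1cc([Mg]Br)cc(OC)c1 | intermediate (not isolated)
8 | (E)-1,2-bis(3,5-dimethoxyphenyl)-3-(4-methoxyphenyl)prop-2-en-1-one | COc1cc(OC)cc(C(=O)/C(c2cc(OC)cc(OC)c2)=C/c2ccc(OC)cc2)c1 | intermediate
9 | (1R)-2-(3,5-dimethoxyphenyl)-5,7-dimethoxy-1-(4-methoxyphenyl)-1H-inden-3-ol (enol of 10; same spatial arrangement at the anisyl-bearing carbon) | OC1=C(c2cc(OC)cc(OC)c2)[C@@H](c2ccc(OC)cc2)c2c(OC)cc(OC)cc12 | intermediate (not isolated)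
10 | (2S,3S)-2-(3,5-dimethoxyphenyl)-4,6-dimethoxy-3-(4-methoxyphenyl)-2,3-dihydro-1H-inden-1-one (aryl groups trans) | O=C1c2cc(OC)cc(OC)c2[C@H](c2ccc(OC)cc2)[C@H]1c1cc(OC)cc(OC)c1 | intermediate
11 | 4-methoxybenzylmagnesium chloride | COc1ccc(C[Mg]Cl)cc1 | starting material
12 | (1R,2S,3S)-2-(3,5-dimethoxyphenyl)-4,6-dimethoxy-1-[(4-methoxyphenyl)methyl]-3-(4-methoxyphenyl)-2,3-dihydro-1H-inden-1-ol (benzyl group trans to the C2 aryl group) | O[C@@]1(Cc2ccc(OC)cc2)c2cc(OC)cc(OC)c2[C@H](c2ccc(OC)cc2)[C@H]1c1cc(OC)cc(OC)c1 | intermediate
13 | (1E,2S,3S)-2-(3,5-dimethoxyphenyl)-4,6-dimethoxy-3-(4-methoxyphenyl)-1-[(4-methoxyphenyl)methylidene]-2,3-dihydro-1H-indene | COc1ccc(/C=C2/c3cc(OC)cc(OC)c3[C@H](c3ccc(OC)cc3)[C@H]2c2cc(OC)cc(OC)c2)cc1 | intermediate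
14 | (1E,2S,3S)-2-(3,5-dihydroxyphenyl)-3-(4-hydroxyphenyl)-1-[(4-hydroxyphenyl)methylidene]-2,3-dihydro-1H-indene-4,6-diol | Oc1ccc(/C=C2/c3cc(O)cc(O)c3[C@H](c3ccc(O)cc3)[C@H]2c2cc(O)cc(O)c2)cc1 | intermediate
15 | (1Z,2S,3S)-2-(3,5-dihydroxyphenyl)-3-(4-hydroxyphenyl)-1-[(4-hydroxyphenyl)methylidene]-2,3-dihydro-1H-indene-4,6-diol (CNP0253309.1) | Oc1ccc(/C=C2\c3cc(O)cc(O)c3[C@H](c3ccc(O)cc3)[C@H]2c2cc(O)cc(O)c2)cc1 | target

**Totals**

Total step count: 8. Longest linear sequence: 8 steps (1 and 2 to 15).

**Steps most likely to fail**

Step 4. The risks are that the chiral acid protonates the aryl vinyl ketone too weakly to outrun a racemic background closure, that the ion pair fails to bias the sense of conrotation, and that E/Z scrambling of the protonated enone uncouples alkene geometry from torquoselectivity.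

Step 6. The risks are proton loss from C2 instead of the benzylic CH2, which flattens C2 and gives the ring-conjugated indene, and ionisation at C1 followed by cationic side reactions. Both become more likely if step 5 delivers some of the C1 epimer whose hydroxyl group is syn to C2–H. In the fallback the alkene is made without a C1 carbinol. It sets out from 10 and returns at 13: a cross-McMurry coupling of 10 with an excess of aldehyde 2 (low-valent titanium from TiCl4 and Zn, pyridine, THF, reflux) places the double bond between the two former carbonyl carbons by construction. The hindered ketone should homocouple slowly, and the stilbene formed from the excess aldehyde is removed by chromatography. No compound outside the list is made.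

Step 8. The risks are a photostationary state that is not driven far enough to the Z side and slow photodegradation of the oxygen-sensitive hexaphenol on long irradiation. In the fallback the Z geometry is built by stereospecific Peterson elimination instead of light. It sets out from 10 and returns at 15.
- (4-Methoxybenzyl)trimethylsilane is metalated at the benzylic carbon (s-BuLi, TMEDA, THF, −78 °C), transmetalated with CeCl3 and added to 10 from the face opposite the C2 aryl group. This should give two β-hydroxysilanes epimeric at the silyl-bearing carbon, separable on silica: (1R,2S,3S)-2-(3,5-dimethoxyphenyl)-4,6-dimethoxy-3-(4-methoxyphenyl)-1-[(S)-(4-methoxyphenyl)(trimethylsilyl)methyl]-2,3-dihydro-1H-inden-1-ol F1 and its epimer (1R,2S,3S)-2-(3,5-dimethoxyphenyl)-4,6-dimethoxy-3-(4-methoxyphenyl)-1-[(R)-(4-methoxyphenyl)(trimethylsilyl)methyl]-2,3-dihydro-1H-inden-1-ol F2.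
- F1 with KH (THF, 0 °C) should undergo syn-elimination and F2 with BF3·OEt2 (CH2Cl2, −78 °C) anti-elimination, so both converge on (1Z,2S,3S)-2-(3,5-dimethoxyphenyl)-4,6-dimethoxy-3-(4-methoxyphenyl)-1-[(4-methoxyphenyl)methylidene]-2,3-dihydro-1H-indene F3.
- Demethylation of F3 with BBr3 as in step 7, quenched cold, gives 15.

**Further compounds**

F0 | step 6 | none | none
F1 | step 8 | (1R,2S,3S)-2-(3,5-dimethoxyphenyl)-4,6-dimethoxy-3-(4-methoxyphenyl)-1-[(S)-(4-methoxyphenyl)(trimethylsilyl)methyl]-2,3-dihydro-1H-inden-1-ol | O[C@@]1([C@H](c2ccc(OC)cc2)[Si](C)(C)C)c2cc(OC)cc(OC)c2[C@H](c2ccc(OC)cc2)[C@H]1c1cc(OC)cc(OC)c1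
F2 | step 8 | (1R,2S,3S)-2-(3,5-dimethoxyphenyl)-4,6-dimethoxy-3-(4-methoxyphenyl)-1-[(R)-(4-methoxyphenyl)(trimethylsilyl)methyl]-2,3-dihydro-1H-inden-1-ol | O[C@@]1([C@@H](c2ccc(OC)cc2)[Si](C)(C)C)c2cc(OC)cc(OC)c2[C@H](c2ccc(OC)cc2)[C@H]1c1cc(OC)cc(OC)c1
F3 | step 8 | (1Z,2S,3S)-2-(3,5-dimethoxyphenyl)-4,6-dimethoxy-3-(4-methoxyphenyl)-1-[(4-methoxyphenyl)methylidene]-2,3-dihydro-1H-indene | COc1ccc(/C=C2\c3cc(OC)cc(OC)c3[C@H](c3ccc(OC)cc3)[C@H]2c2cc(OC)cc(OC)c2)cc1
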